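Positions are given in icetexane numbering (C1–C20).

**Retrosynthetic overview**
1. Komaroviquinone 21 comes from trimethoxyarene hemiketal 20 by oxidative demethylation. Ring C is bought as an arene and the quinone is unmasked last.
2. 20 comes from the acyclic aryl dienoate 17 in one enantioselective acid-catalysed tricyclisation: C4–C5 (ring A), then C10–O (oxa-bridge), then C7–C8 (ring B).
3. 17 comes from vinyl iodide 14 and a zinc ester enolate (C5–C6). 14 comes from syn-carbocupration of arylpropyne 9 (C10–C1), which fixes the alkene geometry that becomes the C5/C10 relative configuration.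
4. 9 comes from arene 5 and methoxyallene (C9–C20). 5 comes from 1,2,4-trimethoxybenzene and acetone.

Assumption: the sense of induction of the chiral acid in step 6 cannot be predicted for this new substrate. Both catalyst antipodes are available, and the one that gives (5S,10S) is meant.

**Step 1**
Reactants: 1 1,2,4-trimethoxybenzene; 2 acetone
Product: 4 2-(2,3,6-trimethoxyphenyl)propan-2-ol, via aryllithium 3 (not isolated)
Conditions: n-BuLi, THF, 0 °C to rt; acetone, −78 °C to rt; H2O
Reagents that add atoms: none
Why: Directed ortho-metalation removes the C3–H flanked by two OMe groups, by far the most acidic one, and the aryllithium adds 1,2 to acetone.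

**Step 2**
Reactants: 4 2-(2,3,6-trimethoxyphenyl)propan-2-ol
Product: 5 2-isopropyl-1,3,4-trimethoxybenzene
Conditions: Et3SiH, TFA, CH2Cl2, 0 °C to rt
Reagents that add atoms: none
Why: In this ionic hydrogenation TFA ionises the tertiary benzylic alcohol, whose cation is stabilised by two ortho OMe groups, and Et3SiH delivers hydride while the aryl ethers stay inert.

**Step 3**
Reactants: 5 2-isopropyl-1,3,4-trimethoxybenzene; 6 methoxyallene
Product: 9 2-isopropyl-1,3,4-trimethoxy-5-(prop-2-yn-1-yl)benzene, via aryllithium 7 (not isolated), via arylmagnesium bromide 8 (not isolated)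
Conditions: n-BuLi, TMEDA, Et2O, 0 °C to rt; MgBr2·OEt2; CuBr (10 mol %), 6, −20 °C to rt; H2O
Reagents that add atoms: none
Why: Directed ortho-metalation takes the veratrole-type C–H (future C9, ortho to one OMe and meta to two more) rather than the C–H whose directing OMe is buttressed by the isopropyl group, and Cu-catalysed SN2′ attack on the CH2 terminus of methoxyallene expels methoxide to give the terminal alkyne.

**Step 4**
Reactants: 9 2-isopropyl-1,3,4-trimethoxy-5-(prop-2-yn-1-yl)benzene; 10 5-bromo-2-methylpent-2-ene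
Product: 14 (1E)-1-iodo-2-[(4-isopropyl-2,3,5-trimethoxyphenyl)methyl]-6-methylhepta-1,5-diene, via Grignard reagent 11 (not isolated), via alkylcopper 12 (not isolated), via alkenylcopper 13 (not isolated)
Conditions: 10, Mg, Et2O; CuBr·SMe2, Et2O/Me2S, −45 °C; 9, −25 °C; I2, THF, −50 to 0 °C
Reagents that add atoms: iodine, II
Why: Normant carbocupration adds RCu·MgBr2·SMe2 syn, with the alkyl group on the internal carbon and Cu on the terminus, and iodinolysis proceeds with retention, so the homoprenyl chain ends up cis to iodine.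

**Step 5**
Reactants: 14 (1E)-1-iodo-2-[(4-isopropyl-2,3,5-trimethoxyphenyl)methyl]-6-methylhepta-1,5-diene; 15 methyl bromoacetate
Product: 17 methyl (3E)-4-[(4-isopropyl-2,3,5-trimethoxyphenyl)methyl]-8-methylnona-3,7-dienoate, via Reformatsky reagent 16 (not isolated)
Conditions: 15, Zn (TMSCl-activated), THF; 14, Pd2(dba)3 (2 mol %), XPhos (5 mol %), THF, rt
Reagents that add atoms: none
Why: This Negishi-type coupling of a Reformatsky reagent with a vinyl iodide retains the alkene geometry, and the weakly basic zinc enolate does not move the β,γ-double bond into conjugation.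

**Step 6 (key step)**
Reactants: 17 methyl (3E)-4-[(4-isopropyl-2,3,5-trimethoxyphenyl)methyl]-8-methylnona-3,7-dienoate
Product: 20 (5S,7S,10S)-7,10-epoxy-11,12,14-trimethoxyicetexa-8,11,13-trien-7-ol, via lactonium ion 18 (not isolated), via methyl ketal 19 (not isolated)
Conditions: confined chiral imidodiphosphorimidate (IDPi) Brønsted acid (5 mol %), (CF3)3COH/CH2Cl2, −20 °C; then 1 M HCl, THF, rt; recrystallise
Reagents that add atoms: water, O
Why: Proposed new method: the chiral acid protonates the more basic, unhindered isopropylidene in its pocket and so picks the enantioface, then the chair-folded C5=C10 alkene adds anti (C4 to C5, ester carbonyl O to C10), which places H-5 trans to O-10 and gives the cis-fused O-methyl lactonium ion 18; its non-nucleophilic counter-ion cannot demethylate it, so the arene C8–H (ortho and para to OMe) attacks C7 from the only face the C20 tether allows, which sets C7 and returns H+ for turnover, and dilute acid then exchanges the ketal OMe for OH; the closest known reaction types are enantioselective acid-catalysed head-to-tail polyene cyclisations terminated by OH or CO2H, and Marson-type oxocarbenium Friedel–Crafts closures of oxa-bridged benzocycloheptanes.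

**Step 7**
Reactants: 20 (5S,7S,10S)-7,10-epoxy-11,12,14-trimethoxyicetexa-8,11,13-trien-7-ol
Product: 21 komaroviquinone
Conditions: (NH4)2Ce(NO3)6, MeCN/H2O, 0 °C
Reagents that add atoms: water, O
Why: CAN oxidative demethylation converts the para-related 11- and 14-OMe groups into the p-quinone and keeps the 12-OMe; no stereocentre is touched, and the bridged hemiketal can only re-close with the same C7 configuration.

**Compound list**
1 | 1,2,4-trimethoxybenzene | COc1ccc(OC)c(OC)c1 | starting material
2 | acetone | CC(C)=O | starting material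
3 | (2,3,6-trimethoxyphenyl)lithium | COc1ccc(OC)c([Li])c1OC | intermediate
4 | 2-(2,3,6-trimethoxyphenyl)propan-2-ol | COc1ccc(OC)c(C(C)(C)O)c1OC | intermediate
5 | 2-isopropyl-1,3,4-trimethoxybenzene | COc1ccc(OC)c(C(C)C)c1OC | intermediate
6 | methoxyallene (1-methoxypropa-1,2-diene) | COC=C=C | starting material
7 | (4-isopropyl-2,3,5-trimethoxyphenyl)lithium | COc1c([Li])cc(OC)c(C(C)C)c1OC | intermediate
8 | (4-isopropyl-2,3,5-trimethoxyphenyl)magnesium bromide | COc1c([Mg]Br)cc(OC)c(C(C)C)c1OC | intermediate
9 | 2-isopropyl-1,3,4-trimethoxy-5-(prop-2-yn-1-yl)benzene | C#CCc1cc(OC)c(C(C)C)c(OC)c1OC | intermediate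
10 | 5-bromo-2-methylpent-2-ene | CC(C)=CCCBr | starting material
11 | (4-methylpent-3-en-1-yl)magnesium bromide | CC(C)=CCC[Mg]Br | intermediate
12 | (4-methylpent-3-en-1-yl)copper, MgBr2·SMe2 complex | CC(C)=CCC[Cu] | intermediate
13 | (E)-alkenylcopper, Cu on C5 cis to the homoprenyl chain | [Cu]/C=C(\CCC=C(C)C)Cc1cc(OC)c(C(C)C)c(OC)c1OC | intermediate
14 | (1E)-1-iodo-2-[(4-isopropyl-2,3,5-trimethoxyphenyl)methyl]-6-methylhepta-1,5-diene | I/C=C(\CCC=C(C)C)Cc1cc(OC)c(C(C)C)c(OC)c1OC | intermediate
15 | methyl bromoacetate | COC(=O)CBr | starting material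
16 | bromo(2-methoxy-2-oxoethyl)zinc | COC(=O)C[Zn]Br | intermediate
17 | methyl (3E)-4-[(4-isopropyl-2,3,5-trimethoxyphenyl)methyl]-8-methylnona-3,7-dienoate (CH2CO2Me cis to the homoprenyl chain) | COC(=O)C/C=C(\CCC=C(C)C)Cc1cc(OC)c(C(C)C)c(OC)c1OC | intermediate
18 | (3aS,7aS) cis-fused 2-methoxy-4,4-dimethyl-7a-(arylmethyl)hexahydrobenzofuran-1-ium (O-methyl lactonium ion) | COC1=[O+][C@]2(Cc3cc(OC)c(C(C)C)c(OC)c3OC)CCCC(C)(C)[C@@H]2C1 | intermediate
19 | (5S,7S,10S)-7,10-epoxy-7,11,12,14-tetramethoxyicetexa-8,11,13-triene | COc1c(C(C)C)c(OC)c2c(C[C@@]34CCCC(C)(C)[C@@H]3C[C@]2(OC)O4)c1OC | intermediate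
20 | (5S,7S,10S)-7,10-epoxy-11,12,14-trimethoxyicetexa-8,11,13-trien-7-ol | COc1c(C(C)C)c(OC)c2c(C[C@@]34CCCC(C)(C)[C@@H]3C[C@]2(O)O4)c1OC | intermediate
21 | komaroviquinone, (5S,7S,10S)-7,10-epoxy-7-hydroxy-12-methoxyicetexa-8,12-diene-11,14-dione | COC1=C(C(C)C)C(=O)C2=C(C[C@@]34CCCC(C)(C)[C@@H]3C[C@]2(O)O4)C1=O | target

**Total steps:** 7. **Longest linear sequence:** 7 (from 1).

**Steps most likely to fail, most likely first**

Step 6. The cascade could stop at the lactone, protonate the internal alkene first, give low ee, or fail in the last Friedel–Crafts closure. The fallback sets out from 17 and separates the three ring closures.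
- LiOH saponification gives the dienoic acid F1.
- A stoichiometric chiral Lewis-acid-assisted Brønsted acid (BINOL monoether·SnCl4, toluene, −78 °C) bicyclises F1 to the cis-fused lactone F2, which is recrystallised to optical purity.
- NBS brominates the only free aromatic position to give the bromolactone F3.
- Bromine–lithium exchange (n-BuLi, THF, −78 °C) closes ring B by Parham-type attack on the lactone carbonyl. After a water quench the route is rejoined at 20.

Step 3. The metalation might not be regioselective, or the SN2′ coupling might be poor. The fallback sets out from 5 and uses bromine as a blocking group.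
- NBS brominates the electronically preferred position (future C8) to give the aryl bromide F4.
- Bromomethylation ((CH2O)n, HBr/AcOH) can then only reach the last free position and gives the benzylic bromide F5.
- Ethynylmagnesium bromide with CuCl replaces the benzylic bromide to give the bromo arylpropyne F6.
- n-BuLi (2.2 equiv) followed by water removes the blocking bromine. The route is rejoined at 9.

Step 4. Carbocupration of the benzylic propargylic alkyne might be low-yielding or poorly regioselective. The fallback sets out from 9 and sets the alkene by hydroxyl-directed hydrometalation instead.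
- Hydroxymethylation (n-BuLi, then paraformaldehyde) gives the propargylic alcohol F7.
- Trans-hydroalumination with Red-Al followed by I2 gives the (Z)-iodo allylic alcohol F8.
- Fe(acac)3-catalysed Kumada coupling with Grignard reagent 11 proceeds with retention and gives the allylic alcohol F9.
- ClCO2Me/pyridine gives the allylic methyl carbonate F10.
- Pd-catalysed decarboxylative carbonylation (Pd(OAc)2/PPh3, CO, 50 °C) bypasses 14, with some risk of alkene geometry scrambling through the π-allyl intermediate. The route is rejoined at 17.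

**Further compounds**
F1 | step 6 | (3E)-4-[(4-isopropyl-2,3,5-trimethoxyphenyl)methyl]-8-methylnona-3,7-dienoic acid | OC(=O)C/C=C(\CCC=C(C)C)Cc1cc(OC)c(C(C)C)c(OC)c1OC
F2 | step 6 | (3aS,7aS)-7a-[(4-isopropyl-2,3,5-trimethoxyphenyl)methyl]-4,4-dimethylhexahydro-1-benzofuran-2(3H)-one | O=C1O[C@]2(Cc3cc(OC)c(C(C)C)c(OC)c3OC)CCCC(C)(C)[C@@H]2C1
F3 | step 6 | (3aS,7aS)-7a-[(2-bromo-4-isopropyl-3,5,6-trimethoxyphenyl)methyl]-4,4-dimethylhexahydro-1-benzofuran-2(3H)-one | O=C1O[C@]2(Cc3c(Br)c(OC)c(C(C)C)c(OC)c3OC)CCCC(C)(C)[C@@H]2C1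
F4 | step 3 | 1-bromo-3-isopropyl-2,4,5-trimethoxybenzene | COc1cc(Br)c(OC)c(C(C)C)c1OC
F5 | step 3 | 1-bromo-2-(bromomethyl)-5-isopropyl-3,4,6-trimethoxybenzene | COc1c(CBr)c(Br)c(OC)c(C(C)C)c1OC
F6 | step 3 | 1-bromo-5-isopropyl-3,4,6-trimethoxy-2-(prop-2-yn-1-yl)benzene | C#CCc1c(Br)c(OC)c(C(C)C)c(OC)c1OC
F7 | step 4 | 4-(4-isopropyl-2,3,5-trimethoxyphenyl)but-2-yn-1-ol | OCC#CCc1cc(OC)c(C(C)C)c(OC)c1OC
F8 | step 4 | (2Z)-3-iodo-4-(4-isopropyl-2,3,5-trimethoxyphenyl)but-2-en-1-ol | OC/C=C(\I)Cc1cc(OC)c(C(C)C)c(OC)c1OC
F9 | step 4 | (2E)-3-[(4-isopropyl-2,3,5-trimethoxyphenyl)methyl]-7-methylocta-2,6-dien-1-ol | OC/C=C(\CCC=C(C)C)Cc1cc(OC)c(C(C)C)c(OC)c1OC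
F10 | step 4 | (2E)-3-[(4-isopropyl-2,3,5-trimethoxyphenyl)methyl]-7-methylocta-2,6-dien-1-yl methyl carbonate | COC(=O)OC/C=C(\CCC=C(C)C)Cc1cc(OC)c(C(C)C)c(OC)c1OC
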